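The runs are calculated with constants of no real substance, noise included.

Percent of the G charged per minute was the unit in which I read these runs: L is the product, and G and solid E are the charges.

all flasks: G 18 mM
- teal: E 22 mM; run made earlier
- grey: E 58 mM; run made earlier
- alpha: E 18.4 mM; time 1.5 h
- theta: E 40.0 mM; time 0.80 h

| run | time / min | L / % | G / % |
|---|---|---|---|
| teal | 8.00 | 8.6 | 91.5 |
| teal | 15.0 | 23.1 | 77.4 |
| teal | 25.0 | 39.9 | 58.7 |
| teal | 50.0 | 75.6 | 25.2 |
| teal | 90.0 | 97.0 | 6.6 |
| grey | 8.00 | 7.3 | 91.9 |
| grey | 25.0 | 40.8 | 58.3 |
| grey | 40.0 | 65.9 | 35.9 |
| grey | 60.0 | 84.2 | 12.8 |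
| grey | 90.0 | 97.8 | 2.2 |

(standard deviation of a reading: 1 percentage point)

- which one finishes higher in amount of L, in percent of the G charged ("neither" within 2 percentage points) (alpha / theta / neither)
- amount of L at the end, in percent of the G charged, alpha
- amount of L at the end, in percent of the G charged, theta

Grey held more E than teal, yet at 25.0 min they read 39.9 % and 40.8 %, so I treated them as one curve while solid E lasted. Grey's steep stretch, from 25.0 min to 40.0 min, gave a pace at which the whole G charge takes 59.8 min. I carried this as the turnover time, because a reading time divided by it estimates the share of G turned over on that curve.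

So theta had 0.803 turnover times and alpha 1.51, which is a longer run than theta's. But the curve bends late, so for theta I read between grey's neighbouring points and got 73.2 %. Alpha's E, 18.4 mM, barely exceeds its G, 18 mM, the limiting reagent, so I expected alpha to fall below grey's 97.8 % at 90.0 min, but I still ranked it first.

The forecast also chose alpha, with 91 % for alpha and 74 % for theta, saying of theta “so it should follow grey and teal at that time”.

The flasks gave 90.0 % for alpha and 73.8 % for theta, so alpha finished higher.

    J ⇌ D, rate k1*(cs1 - [D]) while solid is left; crystals form when [D] > cs1 (solubility = 5.90 mM, k = 0.570 /min)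
    G + Z → L + D (k = 7.10 /M/min)
    E ⇌ Z, rate k3*(cs3 - [Z]) while solid is left; crystals form when [Z] > cs3 (solubility = 12.0 mM, k = 0.0500 /min)

The shorter time holds theta below alpha, and the E charge does not: theta's charge left for alpha's 1.5 h reaches 97.7 %, against 73.8 % at its own time. Its 0.803 turnover times had pointed to 80.3 %, and the flask stands 6.5 percentage points lower, on the bend. Earlier on the curve the same turnover time, put on theta's flask read at 20 min, reckons 33.4 %, and that flask holds 31.0 %.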